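Late in a run the target peak separates the flasks by their base charge: between 90.0 s and 120 s the west run gains 7.7 percentage points of target, and the north-east run gains more, 12 points. So I count protons. Each target uses one nucleophile, which free base first had to release from protonated nucleophile, and sets free one acid, which takes a second free base or else protonates another nucleophile. Each target therefore costs two equivalents of free base as long as no acid stays unbound.

in all of them: solid electrophile 10 mM
- west: free base 1 equiv; protonated nucleophile 1.8 equiv; run made earlier
- north-east: free base 1.7 equiv; protonated nucleophile 1.8 equiv; run made earlier
- south-east: free base 2.3 equiv; protonated nucleophile 1.8 equiv; run made earlier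
- spring: free base 1.20 equiv; protonated nucleophile 1.80 equiv; time 3.0 min
- noon: free base 1.80 equiv; protonated nucleophile 1.80 equiv; time 3.0 min
- dusk: free base 2.70 equiv; protonated nucleophile 1.80 equiv; time 3.0 min

| run | time / s | solid electrophile / % | target / % |
|---|---|---|---|
| west | 25.0 | 86.9 | 8.6 |
| west | 50.0 | 75.3 | 19.3 |
| west | 80.0 | 61.3 | 29.8 |
| west | 90.0 | 58.0 | 33.1 |
| west | 120 | 47.1 | 40.8 |
| north-east | 25.0 | 87.5 | 10.8 |
| north-east | 50.0 | 74.4 | 22.3 |
| north-east | 80.0 | 59.9 | 35.8 |
| north-east | 90.0 | 55.8 | 38.9 |
| north-east | 120 | 41.7 | 51.4 |
| south-east | 10.0 | 95.3 | 3.6 |
| south-east | 20.0 | 89.7 | 8.3 |
| south-east | 40.0 | 79.7 | 18.3 |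
| south-east | 60.0 | 69.7 | 27.1 |
| south-east | 120 | 40.3 | 55.3 |

(standard deviation of a reading: 0.5 percentage points)

- given per volume of solution although it is solid: solid electrophile
- reactions considered so far: solid electrophile <-> electrophile; nucleophile <-> dormant form; electrophile + nucleophile -> acid set free + target; acid set free + free base <-> salt of the base; nucleophile + acid set free <-> protonated nucleophile
- at the start none of the solid electrophile is in solution
- what has only dissolved of solid electrophile counts as not reacted

* part of the solid electrophile that has reacted (what has only dissolved counts as not reacted) at the end, spring
* part of the solid electrophile that has reacted (what has only dissolved counts as not reacted) at the end, noon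
* part of the solid electrophile that has reacted (what has only dissolved counts as not reacted) at the end, dusk
* what raising the equivalents of free base from its lowest to its highest value here does to the part of the solid electrophile that has reacted (what has only dissolved counts as not reacted) (changes below 5 percentage points count as none) (no change / it rises / it falls)

Two amounts stand against each other: the base charged, and twice the electrophile supplied by the asked time. I read the supply from the south-east run, whose solid electrophile loses 59.7% in 120 s; kept up for 3.0 min, that is 89.5% of the charge. Equivalents of free base over twice that fraction give 0.670 for spring, 1.01 for noon and 1.51 for dusk: this ratio is the base cover. With cover under one, nucleophile free or dormant gives out at a target of half the base charge, unless acid stays unbound, which in spring is 0.600 equiv. So I expect spring near that knee, dusk close to its supply, and noon between them.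

The forecast says 65%, 77% and 84%, and for the step from lowest to highest free base: it rises, on the ground: “Free nucleophile is roughly base minus conversion”.

The flasks give 56.8%, 69.1% and 81.1%; from lowest to highest free base, it rises, by 24 points.

    solid electrophile ⇌ electrophile, rate k1*(cs1 - [electrophile]) while solid is left; crystals form when [electrophile] > cs1 (solubility = 3.40 mM, k = 0.0160 s⁻¹)
    nucleophile ⇌ dormant form (K = 1.30, k = 0.00670 s⁻¹)
    electrophile + nucleophile → acid set free + target (k = 18.0 M⁻¹ s⁻¹)
    acid set free + free base ⇌ salt of the base, settled at all times (K = 5.40 × 10⁵ M⁻¹)
    nucleophile + acid set free ⇌ protonated nucleophile, settled at all times (K = 7100 M⁻¹)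

In spring free base is down to 0.352% of its charge by 1.50 min, and coupling goes on: at 3.00 min target stands at 56.8% with 2.31 mM of acid set free. In dusk, cover 1.51, free base still stands at 5.93% of its charge at the end, with electrophile at 6.62%. The neighbour with 6.0 mM of solid electrophile could receive more than its charge, so its fraction counts as one and its cover is 1.35; it ends with solid electrophile at 0% and target at 96.6%.

(The data were generated by integration for substances that don't exist, and the scatter is random.)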